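**The balance.** Substrate plus product was my invariant in the north flask: at 72.0 h the two summed to 101% of the substrate charged, so I read lost substrate as product made.

| setting | north | south-east | flask |
|---|---|---|---|
| substrate | 0.25 M | 0.38 M | 0.25 M |
| coupling partner | 0.237 M | 0.237 M | 0.237 M |
| temperature | 60 °C | 60 °C | 60 °C |
| remark | the very flask that is asked about, followed so far | run made earlier |  |
| time |  |  | 4.0 d |

- north (time / h: product / %, substrate / %): 6.00: 18.1, 82.0; 10.0: 30.5, 69.0; 15.0: 41.2, 58.1; 20.0: 48.4, 51.4; 30.0: 54.8, 45.8; 48.0: 57.7, 41.9; 72.0: 59.2, 41.9
- south-east (time / h: product / %, substrate / %): 3.00: 9.6, 91.4; 6.00: 22.1, 77.7; 8.00: 29.3, 71.1; 12.0: 38.1, 61.8; 15.0: 41.5, 58.6; 20.0: 43.9, 56.4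

(readings scatter by 0.3 percentage points)

- what is added takes up no volume worth counting
- the earlier runs do not show what temperature does; that part of a forecast is a guess

- Thursday's: at 4.0 d add coupling partner, 50.0% of the amount charged, then wait 50 h
- Tuesday's: at 4.0 d take out 90% of the by-product then present, then wait 50 h
- Wednesday's: at 4.0 d raise the temperature by 25 K, then wait 50 h
- Friday's: change nothing and wait 50 h more

* product, in percent of the substrate first charged, at 4.0 d
* the option that brings most further product ("none" if no option brings more than 2 percentage points) (Thursday's / Tuesday's / Wednesday's / Friday's / none)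
* product present, in percent of the substrate first charged, after Thursday's
* product present, in percent of the substrate first charged, after Wednesday's

**First estimate.** The north readings flattened after 48.0 h, so for 4.0 d I took the last reading, 59.2%, with 41.9% of the substrate unused. That product is 0.148 M, from 0.237 M of coupling partner, and I counted one partner per product. Why, then, did it stop? North gave 62.4% as moles of product standing per mole of coupling partner charged, the partner yield.

**First doubt.** A yield is useful when nearly constant, but south-east, with more substrate, read 70.4%. It moves with substrate, so I froze north's value for north's flask.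

**Second doubt.** A balance of forward and back steps could also hold the stop, in place of partner lost on an unseen path, and I did not test the two against the readings. I preferred the lost partner, as a judgement and not a proof.

**My reckoning.** Thursday's adds 0.118 M of partner. At the frozen yield that brings 30 percentage points, which is less than the unused substrate, so there was room. I reckoned 88.8% after Thursday's. On this view Tuesday's and Friday's brought nothing, and I guessed that heating left the last reading standing.

**The forecast.** It gave 59.2%, Tuesday's as best, 70% after Thursday's and 58% after Wednesday's: “Tuesday's narrowly wins”. We parted on the best option and on Thursday's figure. Its own figures put Tuesday's at 72%, so choosing Thursday's cost little even on its view.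

**What came.** At 4.0 d the flask gave 58.7%, and Thursday's was best, reaching 92.4%, while Wednesday's stood at 58.7%.

    2 coupling partner → homo dimer (k = 0.170 M⁻¹ h⁻¹, Ea = 92.0 kJ mol⁻¹)
    substrate + coupling partner + by-product → product + 2 by-product (k = 5.24 M⁻² h⁻¹, Ea = 51.0 kJ mol⁻¹)
    substrate + coupling partner → product + by-product (k = 0.0905 M⁻¹ h⁻¹, Ea = 99.0 kJ mol⁻¹)
    (constants at 60 °C)

**Partner yield.** At 96.0 h the coupling partner, the limiting reagent, had 0.0115% of its charge free, with 41.3% of the substrate still there. The flask's partner yield was 61.9%, and the added partner's was 71.0%. Frozen at 62.4%, the yield gives 23.9% for a neighbour flask charged with 0.62 M of substrate. That flask stood at 31.4%, a partner yield of 82.1%.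

All runs are calculated with made-up constants.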